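The target turns into its isomer and back with a relaxation half-life, by that step alone and reckoned for west, of 0.685 s, shorter than the 20 s of south-east, the shortest of the asked times, so I reckoned the coupling first and let the split between the two follow from it.

in all of them: electrophile 5.0 mM; free base 3.00 equiv; protonated nucleophile 1.10 equiv
- south-east: time 20 s
- west: time 60 s
- north-west: time 180 s

    electrophile + nucleophile → acid set free + target (k1 = 100 L mol⁻¹ s⁻¹)
    nucleophile + acid set free ⇌ protonated nucleophile, settled at all times (K2 = 1.0 × 10⁵ L mol⁻¹)
    acid set free + free base ⇌ salt of the base (K3 = 2.70 × 10⁵ L mol⁻¹, k3 = 40.9 L mol⁻¹ s⁻¹)
    nucleophile ⇌ dormant form (K4 = 0.50, k4 = 0.0192 s⁻¹)
    acid set free → by-product carried off (k5 = 0.105 s⁻¹)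
    target ⇌ isomer of the product (K6 = 2.5, k6 = 0.723 s⁻¹)

1. which of these there is most of at the end, counted by the electrophile in it, south-east (target / electrophile / isomer of the product)
2. which of these there is most of at the end, counted by the electrophile in it, west (target / electrophile / isomer of the product)
3. which of these there is most of at the end, counted by the electrophile in it, north-west (target / electrophile / isomer of the product)
4. the largest of these amounts at the end, in percent of the electrophile charged, south-east
5. the largest of these amounts at the end, in percent of the electrophile charged, west
6. the largest of these amounts at the end, in percent of the electrophile charged, north-west

I took the balance of step 2 as holding and reckoned with what it leaves free. Each coupling sets free one acid, and the protonated nucleophile gives up another to replace the nucleophile used, so acid appears at two per coupling. It leaves through the free base and the carrying-off step at a first-order constant of 0.718 s⁻¹ at the start. Putting that steady flow into the balance gave free nucleophile at 3.98% of the electrophile charged, and so a pseudo-first-order constant for the electrophile of 0.0199 s⁻¹. The steady flow is fair because the acid lives 1.39 s, far less than the 50.3 s of the electrophile.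

The weak link was that this constant belongs to the start, while the free base is being consumed. A share of 85.4% of the acid goes to the base at the start, and keeping that share, I reckoned that when half the electrophile has coupled, one equivalent of acid has appeared and the base stands near 2.15 equiv. The acid then leaves at 0.544 s⁻¹, while by a count of one lost per coupling, protonated nucleophile per electrophile stands at 1.20. Reforged at that midpoint, the coupling constant, the fraction of the remaining electrophile taken each second, is 0.0181 s⁻¹. The short relaxation lets the coupled part divide at once, with 71.4% as isomer. I committed to electrophile at 69.7% for south-east, isomer of the product at 47.3% for west, and isomer of the product at 68.7% for north-west.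

The forecast named electrophile at 67% for south-east, isomer of the product at 47% for west and isomer of the product at 70% for north-west, holding that “the acid set free is scavenged by the base at a limited rate”. For south-east its figure stood lower than mine.

The flasks gave electrophile at 68.8% for south-east, isomer of the product at 46.2% for west and isomer of the product at 68.0% for north-west. In west, the coupling constant left 33.8% of the electrophile by reckoning, and the flask held 34.8%. The neighbouring flask was west read later, at 1.5 min, and there the same constant gave 19.6% electrophile and 57.4% isomer of the product, while that reading held 21.3% electrophile and 56.0% isomer of the product.

The rate constants were chosen freely, and the outcome is calculated.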